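The earlier runs and the new flask were computed on assumed constants; the scatter is artificial.

We decide to reckon this flask from one number of the west run, not from the shape of its curve.

- west: E 0.85 M; Q 2.21 M; D 7.1 mM; J 3.4 mM; run made earlier
- flask: E 1.7 M; Q 2.21 M; D 7.1 mM; J 3.4 mM; time 6.0 d

west run (percent of the E charged)

| time / d | X / % | Z / % |
|---|---|---|
| 0.0417 | 11.8 | 1.1 |
| 0.208 | 14.8 | 2.8 |
| 1.04 | 11.0 | 25.8 |
| 5.00 | 3.3 | 83.9 |

(standard deviation of a reading: 0.5 percentage points)

* time, not beyond 6.0 d, at which the flask holds most X
* the amount of X, in percent of the E charged, at that time



How much X can stand beside E? We take E as what the charge lacks after X and Z, so the west reading at 0.208 d gives, within its scatter, the standing ratio, X over E once their exchange has caught up: 0.180. Of the part not yet Z, X then holds the fraction 15.2%, and that is our ceiling.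

Does the ceiling carry over to the flask, with twice the E? If the exchange is first order in E both ways, a ratio of fractions ignores the charge, though the west run by itself does not test this.

How soon is the ceiling reached? The first west reading, 11.8% at 0.0417 d, lies far enough below it that the gap, so read, halves every 0.0194 d, much shorter than the time of the second reading. After 5 half-lives, 0.0969 d, the gap is within the scatter, and the Z of the second west reading costs X just 0.43 percentage points. The flask is charged with as much D as the west run, so we expect its X near the ceiling at about that time.

The forecast gives 15% at 0.3 d, reasoning “if this is first order in E, percentages barely change with doubled E”; its amount matches ours, and its time is later than ours.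

The flask reaches 14.7% at 0.134 d, and the top is so flat that X stays within 5 percent of it until 0.328 d, later than the forecast's time.

    Q + G → L + Z (k = 37.3 /M/h)
    E + D ⇌ D + X (K = 0.180, k = 32.5 /M/h)
    J ⇌ L (K = 3.30, k = 0.102 /h)
    L + X ⇌ G (K = 2.80 /M, k = 60.5 /M/h)

The largest single effect on that top is the way back from D + X to E + D: the run without it climbs to 70.1% instead of 14.7%. The standing ratio returns in the flask at its best time as 0.175. In the neighbouring flask charged with a quarter of the J, X and E stand at 8.63% and 48.8% after 6.00 d, a ratio of 0.177.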